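Pdt at the asked time was what I wanted from this flask, which differs from the two earlier runs in its loading of Ctl.

all flasks: Sbt 0.15 M; Tsp 20 mM (held)
- Sunday's: Ctl 3.1 mol%; run made earlier
- Wednesday's: Ctl 7.1 mol%; run made earlier
- flask: Ctl 4.7 mol%; time 25 h

| run | time / h | Pdt / % | Sbt / % |
|---|---|---|---|
| Sunday's | 4.00 | 15.8 | 83.3 |
| Sunday's | 10.0 | 39.8 | 61.1 |
| Sunday's | 20.0 | 66.6 | 33.5 |
| Sunday's | 30.0 | 82.5 | 18.0 |
| Wednesday's | 4.00 | 20.8 | 78.6 |
| Wednesday's | 10.0 | 50.5 | 49.7 |
| Wednesday's | 20.0 | 79.9 | 20.5 |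
| Wednesday's | 30.0 | 91.4 | 8.4 |

(standard deviation of a reading: 0.5 percentage points)

* Pdt at 25 h, in percent of the Sbt charged
* concentration of Tsp2 in solution at 25 h, in percent of saturation

I read the two tables row against row through a loss number L, the natural logarithm of Sbt charged over Sbt left. Wednesday's L over Sunday's L was 1.32 at 4.00 h, 1.42 at 10.0 h, 1.45 at 20.0 h and 1.44 at 30.0 h, so the last two rows, which bracket the asked time, nearly agreed. Against a loading ratio of 2.29, the 20.0 h row gave the apparent order in Ctl, the power of the loading that L follows: n = 0.448. That is close to half, which I took as a hint that Ctl stood largely paired with itself in a fast step.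

Midway between those rows, Sunday's L was 1.40. Scaled to this flask's loading it became 1.69. Since Pdt and Sbt summed to 100% in Sunday's 20.0 h row, I reckoned 81.6% of Pdt. I committed to no figure for Tsp2.

The forecast gave 81.8% of Pdt (79.5% to 84%), against my 81.6%, and 96% of saturation (85% to 100%), saying: “The rise time of about 5 h suggests near saturation by 25 h.”

The flask gave 82.0% of Pdt and 88.1% of saturation, with 65.5% of the catalyst charged standing as Tsp3 at 25.0 h.

    Tsp ⇌ Tsp2, rate k1*(csat - [Tsp2]) (kL = 0.910 /h)
    Sbt + Tsp2 + Ctl ⇌ Ctl + Pdt (K = 1000 /M, k = 2300 /M²/h)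
    2 Ctl ⇌ Tsp3, settled at all times (K = 390 /M)

Applied to Sunday's 30.0 h row, n gave 87.3% of Pdt at this loading, and the computed value there is 87.3%.

For the neighbour flask with 2.8 mol% of Ctl, n gave 73.9% of Pdt at 25 h; the computed result is 74.1%.

(The earlier runs and the new flask were computed for an exercise; noise was put on by code.)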